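**Assumptions:** Ethyl dihydroferulate (6) and both enantiomers of Rh2(PTTL)4 are treated as purchasable. The sense of induction in Step 7 is extrapolated from benzylic-ether insertions, where the (S)-catalyst gives the (2R) series, and has not been confirmed for this substrate.

**Numbering:** C2 and C3 are the dihydrobenzofuran carbons. C1' is the carbinol carbon of the carbocycle, C3' is CHOH, and C4' is CHOMe.

## Retrosynthetic overview

1. Two disconnections are avoided: the biomimetic phenol coupling followed by ring reduction, and the addition of a C2 anion to a cyclohexanone.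
2. C3'/C4' are set last. The C1'-OH directs epoxidation of cyclohexenol 13, and trans-diaxial MeOH opening at C4' follows.
3. 13 comes from one LiAlH4 operation on 12. The two esters are latent CH2OH groups and the oxirane is the latent C1' tertiary alcohol, so no protecting groups are used.
4. Key step: the C2–C3 bond and the furan ring are closed by a catalyst-controlled Rh-carbene 1,5-C–H insertion into the ArO–CH2 group next to the quaternary oxirane carbon.
5. Ring order: carbocycle (Diels–Alder), oxirane (Sharpless AE, sets C1'), aryl ether (Mitsunobu), dihydrofuran (C–H insertion), second oxirane, then opening.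

## Route

**Step 1**
Reactants: 1, 1,3-butadiene; 2, methyl propiolate
Product: 3, methyl cyclohexa-1,4-diene-1-carboxylate
Conditions: toluene, BHT (cat.), sealed tube, 120 °C
Reagents that add atoms: none beyond 1 and 2
Why: A thermal Diels–Alder [4+2] of an electron-poor alkyne with butadiene gives the skipped 1,4-diene directly, and no stereocentre is formed.

**Step 2**
Reactants: 3
Product: 4, (cyclohexa-1,4-dien-1-yl)methanol
Conditions: DIBAL-H (2.2 equiv), CH2Cl2, −78 to 0 °C
Reagents that add atoms: none
Why: This is a 1,2-hydride reduction of the enoate to the allylic alcohol under non-basic conditions, so the skipped diene neither conjugates nor aromatises.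

**Step 3**
Reactants: 4
Product: 5, [(1S,6S)-7-oxabicyclo[4.1.0]hept-3-en-1-yl]methanol
Conditions: Ti(OiPr)4 (10 mol %), L-(+)-DIPT (12 mol %), TBHP (decane), 4 Å MS, CH2Cl2, −20 °C
Reagents that add atoms: tert-butyl hydroperoxide, CC(C)(C)OO
Why: In the Sharpless asymmetric epoxidation only the alkene of the allylic alcohol is oxidised, and L-(+)-tartrate gives the (S,S) series as it does for 1-cyclohexenylmethanol-type substrates, which fixes the C1'–O stereocentre for the rest of the route.

**Step 4**
Reactants: 6, ethyl 3-(4-hydroxy-3-methoxyphenyl)propanoate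
Product: 7, ethyl 3-(4-hydroxy-3-iodo-5-methoxyphenyl)propanoate
Conditions: BnMe3N·ICl2, NaHCO3, CH2Cl2/MeOH, rt
Reagents that add atoms: benzyltrimethylammonium dichloroiodate, C[N+](C)(C)Cc1ccccc1.Cl[I-]Cl
Why: This is a phenol-selective electrophilic aromatic iodination, and because the para position is blocked the iodine enters the only free position ortho to OH.

**Step 5**
Reactants: 5 and 7
Product: 8, ethyl 3-[3-iodo-5-methoxy-4-({(1S,6S)-7-oxabicyclo[4.1.0]hept-3-en-1-yl}methoxy)phenyl]propanoate
Conditions: PPh3, DIAD, THF, 0 °C to rt
Reagents that add atoms: none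
Why: Mitsunobu etherification of the acidic iodoguaiacol takes place at the primary oxiranylmethyl carbon, which is tied back and far more SN2-active than a true neopentyl carbon, and no stereocentre is touched.

**Step 6**
Reactants: 8; 9, ethyl diazoacetate
Product: 10, ethyl 2-diazo-2-[5-(3-ethoxy-3-oxopropyl)-3-methoxy-2-({(1S,6S)-7-oxabicyclo[4.1.0]hept-3-en-1-yl}methoxy)phenyl]acetate
Conditions: Pd(PPh3)4 (5 mol %), Ag2CO3 (0.5 equiv), Et3N, toluene, rt
Reagents that add atoms: ethyl diazoacetate, CCOC(=O)C=[N+]=[N-]
Why: Pd-catalysed deprotonative cross-coupling of an aryl iodide with the diazo C–H retains N2 and gives the donor/acceptor carbene precursor in one step, while the non-allylic oxirane and the isolated alkene are inert at rt.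

**Step 7 (key step)**
Reactants: 10
Product: 11, ethyl (2S,3R)-5-(3-ethoxy-3-oxopropyl)-7-methoxy-2-[(1R,6S)-7-oxabicyclo[4.1.0]hept-3-en-1-yl]-2,3-dihydro-1-benzofuran-3-carboxylate (2,3-cis; the C1' descriptor changes only because the CIP ranking changes)
Conditions: Rh2(R-PTTL)4 (1 mol %), 4 Å MS, toluene, slow addition, −40 to 0 °C
Reagents that add atoms: none
Why: Proposed new method: this is an intramolecular Rh(II) donor/acceptor-carbene 1,5-C–H insertion, whose closest known type is the cis-selective, highly enantioselective insertion of 2-(benzyloxy)aryl diazoacetates with phthaloyl-tert-leucinate dirhodium catalysts, extended here to an α-aryloxy CH2 flanked by a fully substituted oxirane carbon; the ether oxygen stabilises the hydride-transfer-like three-centre transition state, the only 1,5-C–H bonds are the two on C2, quaternary C1' removes any 1,6 competitor, the ring alkene would need an eight-membered transition state, the tied-back oxirane is smaller than a silyloxy quaternary carbon and has no O–H, and since insertion proceeds with retention the catalyst pocket selects the pro-S hydrogen to give (2S) with the kinetic cis ester at C3.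

**Step 8**
Reactants: 11
Product: 12, the (2S,3S) 2,3-trans epimer of 11
Conditions: NaOEt (0.2 equiv), EtOH, 0 °C to rt
Reagents that add atoms: none
Why: Base-mediated thermodynamic epimerisation of the benzylic α-ester centre moves CO2Et anti to the bulky C2 group and sets the C3 configuration; ethoxide exchange with the ethyl esters is degenerate, C2 is not acidic, and ring-opening E1cB would require a disfavoured reverse 5-endo process.

**Step 9**
Reactants: 12
Product: 13, (1S)-1-[(2S,3R)-3-(hydroxymethyl)-5-(3-hydroxypropyl)-7-methoxy-2,3-dihydro-1-benzofuran-2-yl]cyclohex-3-en-1-ol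
Conditions: LiAlH4 (excess), THF, 0 to 65 °C; Rochelle salt work-up
Reagents that add atoms: none
Why: This global hydride reduction converts both esters to CH2OH and opens the trisubstituted oxirane by SN2 attack at the secondary carbon with the C1'–O bond untouched, giving the (1'S) tertiary alcohol, and the trans C2/C3 geometry blocks 5-exo attack of the new alkoxide on the oxirane because that product would be a trans-fused 5/5 system.

**Step 10**
Reactants: 13
Product: 14, (1S,3S,6R)-3-[(2S,3R)-3-(hydroxymethyl)-5-(3-hydroxypropyl)-7-methoxy-2,3-dihydro-1-benzofuran-2-yl]-7-oxabicyclo[4.1.0]heptan-3-ol (oxirane cis to the tertiary OH)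
Conditions: VO(acac)2 (5 mol %), TBHP (1.3 equiv, decane), CH2Cl2, 0 °C to rt
Reagents that add atoms: tert-butyl hydroperoxide, CC(C)(C)OO
Why: In this hydroxyl-directed vanadium epoxidation of a tertiary homoallylic cyclohexenol, as seen with terpinen-4-ol-type substrates, the bulky C1' substituent sits equatorial, so the axial OH delivers oxygen to its own face and places the C3'–O bond cis to C1'-OH.

**Step 11**
Reactants: 14
Product: 15, (1S,3S,4S)-1-[(2S,3R)-3-(hydroxymethyl)-5-(3-hydroxypropyl)-7-methoxy-2,3-dihydro-1-benzofuran-2-yl]-4-methoxycyclohexane-1,3-diol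
Conditions: Yb(OTf)3 (10 mol %), MeOH, rt
Reagents that add atoms: methanol, CO
Why: In this Lewis-acid epoxide methanolysis under Fürst–Plattner control, the half-chair with the large group equatorial and the OH axial (bridged to the oxirane O by Yb) allows trans-diaxial attack only at the distal C4', a preference reinforced by the inductive effect of C1'–O, and this gives C4'-OMe with inversion and C3'-OH with retention, cis to C1'-OH.

## Compound list

| No. | Name | SMILES | Role |
|---|---|---|---|
| 1 | 1,3-butadiene | C=CC=C | starting material |
| 2 | methyl propiolate | C#CC(=O)OC | starting material |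
| 3 | methyl cyclohexa-1,4-diene-1-carboxylate | COC(=O)C1=CCC=CC1 | intermediate |
| 4 | (cyclohexa-1,4-dien-1-yl)methanol | OCC1=CCC=CC1 | intermediate |
| 5 | [(1S,6S)-7-oxabicyclo[4.1.0]hept-3-en-1-yl]methanol | OC[C@@]12CC=CC[C@@H]1O2 | intermediate |
| 6 | ethyl 3-(4-hydroxy-3-methoxyphenyl)propanoate | CCOC(=O)CCc1ccc(O)c(OC)c1 | starting material |
| 7 | ethyl 3-(4-hydroxy-3-iodo-5-methoxyphenyl)propanoate | CCOC(=O)CCc1cc(I)c(O)c(OC)c1 | intermediate |
| 8 | iodoaryl oxiranylmethyl ether | CCOC(=O)CCc1cc(I)c(OC[C@@]23CC=CC[C@@H]2O3)c(OC)c1 | intermediate |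
| 9 | ethyl diazoacetate | CCOC(=O)C=[N+]=[N-] | starting material |
| 10 | aryl diazoacetate | CCOC(=O)CCc1cc(C(=[N+]=[N-])C(=O)OCC)c(OC[C@@]23CC=CC[C@@H]2O3)c(OC)c1 | intermediate |
| 11 | (2S,3R)-cis dihydrobenzofuran diester oxirane | COc1cc(CCC(=O)OCC)cc2c1O[C@H]([C@@]13CC=CC[C@@H]1O3)[C@@H]2C(=O)OCC | intermediate |
| 12 | (2S,3S)-trans dihydrobenzofuran diester oxirane | COc1cc(CCC(=O)OCC)cc2c1O[C@H]([C@@]13CC=CC[C@@H]1O3)[C@H]2C(=O)OCC | intermediate |
| 13 | cyclohexenol triol | COc1cc(CCCO)cc2c1O[C@H]([C@]1(O)CCC=CC1)[C@H]2CO | intermediate |
| 14 | cis-epoxy triol | COc1cc(CCCO)cc2c1O[C@H]([C@]1(O)CC[C@H]3O[C@H]3C1)[C@H]2CO | intermediate |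
| 15 | (1S,3S,4S)-1-[(2S,3R)-3-(hydroxymethyl)-5-(3-hydroxypropyl)-7-methoxy-2,3-dihydro-1-benzofuran-2-yl]-4-methoxycyclohexane-1,3-diol | COc1cc(CCCO)cc2c1O[C@H]([C@]1(O)CC[C@H](OC)[C@@H](O)C1)[C@H]2CO | target |

## Step count

- **Total steps:** 11
- **Longest linear sequence:** 10 (Steps 1–3 and 5–11)

## Three steps most likely to fail

1. **Step 7.**
   - Risks: low reactivity at the hindered CH2, carbene attack on the oxirane oxygen (ylide formation or deoxygenation), and a mismatched or reversed sense of induction.
   - Fallback: give up C–H insertion and make the C2–C3 bond by aldol chemistry.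
     - Oxidise 5 to the epoxy aldehyde.
     - Run an Evans boron syn-aldol with the N-[(2-bromo-3-methoxy-5-substituted-phenyl)acetyl]oxazolidinone.
     - Close O1–C7a by intramolecular Cu-catalysed O-arylation. Retention at C2 means the syn aldol gives the trans ring.
     - Remove the auxiliary reductively to rejoin the route at 13.

2. **Step 6.**
   - Risk: an electron-rich, ortho-alkoxy aryl iodide may couple poorly with the diazo ester.
   - Fallback: reach the carbene from a carbonyl precursor. Carry out I/Mg exchange on 8 (iPrMgCl·LiCl), trap with diethyl oxalate to give the aryl glyoxylate, and convert it to the tosylhydrazone. Generate the diazo compound in situ (Bamford–Stevens) under the Rh catalyst.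

3. **Step 11.**
   - Risk: some attack at C3' would give the regioisomeric methyl ether.
   - Fallback: remove the regiochemical question by building the OMe carbon into the ring. Use 2-methoxybutadiene in Step 1, which gives the para adduct with a C4'(OMe)=C3' enol ether. Replace Steps 10 and 11 with hydroboration–oxidation steered by the C1' alkoxide. Boron goes to C3' on the hydroxyl face, and syn addition gives the trans C3'-OH/C4'-OMe pair.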